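**Retrosynthetic overview**
1. Target ⇒ tetralin 24 by C6 lithiation/carboxylation and removal of both MOM groups.
2. 24 ⇒ tetralone 11 + secondary alkylboronic acid 20: the C4–C11 bond is made by a 1,2-shift of the chiral alkyl group from boron to the diazo carbon of the tetralone hydrazone (new reductive coupling).
3. 11 ⇒ dihydronaphthalene 8 by benzylic oxidation and Ir-catalysed asymmetric hydrogenation (sets C1).
4. 8 ⇒ cyclopropyl carbinol 6 by cationic ring expansion of the cyclopropane into the six-membered carbocycle (the only ring formed; the aromatic ring comes from catechol) ⇒ MOM-guaiacol 3 (ortho-lithiation) + cyclopropyl methyl ketone.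
5. 20 ⇒ lithiation–borylation (1,2-metalate shift, sets C11) of ethyl carbamate 13 with boronate 16, made from (S)-2-methylpent-4-en-1-ol (C15).

Assumption: (S)-2-methylpent-4-en-1-ol and (+)-sparteine are bought; target positions use serrulatane numbering (C1 = ring CHMe, C4 = ring CH carrying the side chain, C6 = C–CO2Me, C7 = C–OMe, C8 = C–OH, C11 and C15 = side-chain CHMe).

**Route**

Step 1
Reactants: 1 catechol
Product: 2 guaiacol (2-methoxyphenol)
Conditions: MeI (1.0 equiv), K2CO3 (1.05 equiv), acetone, 56 °C; extraction into aq. NaOH removes veratrole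
Reagents that add atoms: iodomethane, CI
Why: Williamson O-methylation of the catechol mono-anion with one equivalent of base and MeI stops mainly at the mono-ether, and the phenolic product is separated from the neutral diether by base extraction.

Step 2
Reactants: 2 guaiacol
Product: 3 1-methoxy-2-(methoxymethoxy)benzene
Conditions: NaH, THF, 0 °C; MOMCl, 0 °C → rt
Reagents that add atoms: chloromethyl methyl ether, COCCl
Why: MOM protection of the phenoxide (Williamson-type alkylation) installs the ortho-directing group for step 3 and masks the future C8 phenol.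

Step 3
Reactants: 3 1-methoxy-2-(methoxymethoxy)benzene; 4 cyclopropyl methyl ketone
Product: 6 1-cyclopropyl-1-[3-methoxy-2-(methoxymethoxy)phenyl]ethan-1-ol (racemic), via aryllithium 5 (not isolated)
Conditions: n-BuLi (1.1 equiv), THF, 0 °C → rt; then 4, −78 °C → rt; H2O
Reagents that add atoms: none
Why: Directed ortho-metalation occurs next to OMOM (the stronger director; this carbon becomes C8a) and the aryllithium adds 1,2 to the ketone; the carbinol stereocentre is lost in step 4.

Step 4
Reactants: 6 1-cyclopropyl-1-[3-methoxy-2-(methoxymethoxy)phenyl]ethan-1-ol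
Product: 8 6-methoxy-5-(methoxymethoxy)-4-methyl-1,2-dihydronaphthalene, via cyclopropylcarbinyl cation 7 (not isolated)
Conditions: Bi(OTf)3 (2 mol %), 4 Å MS, CH2Cl2, −20 → 0 °C
Reagents that add atoms: none
Why: Ionisation gives a tertiary benzylic cyclopropylcarbinyl cation whose cyclopropane CH2 is attacked by the only free ortho carbon (para to OMe), so the three-membered ring is expanded into the six-membered carbocycle with a C1=C2 double bond (cyclopropylcarbinyl–homoallyl rearrangement ended by Friedel–Crafts cyclialkylation; no stereocentre is formed).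

Step 5
Reactants: 8 6-methoxy-5-(methoxymethoxy)-4-methyl-1,2-dihydronaphthalene
Product: 9 (1R)-7-methoxy-8-(methoxymethoxy)-1-methyl-1,2,3,4-tetrahydronaphthalene
Conditions: [Ir(cod)(tBu-PHOX-type P,N ligand)]BArF (1 mol %, ligand enantiomer that gives 1R), H2 (50 bar), CH2Cl2, rt
Reagents that add atoms: none
Why: Iridium–phosphinooxazoline asymmetric hydrogenation of unfunctionalised trisubstituted aryl alkenes (1-methyl-3,4-dihydronaphthalenes are standard substrates) sets C1 as R under catalyst control.

Step 6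
Reactants: 9 (1R)-7-methoxy-8-(methoxymethoxy)-1-methyl-1,2,3,4-tetrahydronaphthalene
Product: 11 (4R)-6-methoxy-5-(methoxymethoxy)-4-methyl-3,4-dihydronaphthalen-1(2H)-one, via benzylic alcohol 10 (not isolated)
Conditions: DDQ (2.3 equiv), 1,4-dioxane/H2O (9:1), 0 °C → rt
Reagents that add atoms: water, O
Why: DDQ benzylic oxidation by hydride abstraction takes place at the CH2 para to the coplanar OMe group (the tertiary C1–H is hindered and sits ortho to the twisted, flanked OMOM group), water traps the cation and the p-methoxybenzylic alcohol is oxidised on to the ketone, leaving C1 untouched.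

Step 7
Reactants: 12 ethanol
Product: 13 ethyl N,N-diisopropylcarbamate
Conditions: NaH, THF, 0 °C; iPr2NCOCl, reflux
Reagents that add atoms: N,N-diisopropylcarbamoyl chloride, CC(C)N(C(C)C)C(Cl)=O
Why: O-Carbamoylation gives the Hoppe carbamate, which acidifies the OCH2 group and later serves as the leaving group of the 1,2-metalate shift.

Step 8
Reactants: 14 (2S)-2-methylpent-4-en-1-ol
Product: 15 (4S)-5-(methoxymethoxy)-4-methylpent-1-ene
Conditions: NaH, THF, 0 °C; MOMCl
Reagents that add atoms: chloromethyl methyl ether, COCCl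
Why: MOM protection of the primary alcohol (Williamson-type alkylation) does not touch the stereocentre, which becomes C15 of the target (chiral pool).

Step 9
Reactants: 15 (4S)-5-(methoxymethoxy)-4-methylpent-1-ene
Product: 16 2-[(4S)-5-(methoxymethoxy)-4-methylpentyl]-4,4,5,5-tetramethyl-1,3,2-dioxaborolane
Conditions: HBpin (1.2 equiv), [Ir(cod)Cl]2 (1.5 mol %), dppm (3 mol %), CH2Cl2, rt
Reagents that add atoms: pinacolborane, CC1(C)OBOC1(C)C
Why: Iridium-catalysed anti-Markovnikov hydroboration of the terminal alkene gives the linear primary pinacol boronate.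

Step 10
Reactants: 13 ethyl N,N-diisopropylcarbamate; 16 2-[(4S)-5-(methoxymethoxy)-4-methylpentyl]-4,4,5,5-tetramethyl-1,3,2-dioxaborolane
Product: 19 2-[(2S,6S)-7-(methoxymethoxy)-6-methylheptan-2-yl]-4,4,5,5-tetramethyl-1,3,2-dioxaborolane, via lithiated carbamate 17 (not isolated), via boronate complex 18 (not isolated)
Conditions: 13 (1.3 equiv), s-BuLi, (+)-sparteine, Et2O, −78 °C, 5 h; then 16, −78 °C; MgBr2·OEt2, reflux
Reagents that add atoms: none
Why: Sparteine-mediated asymmetric deprotonation gives the configurationally stable (R)-α-lithio carbamate, which is borylated with retention and then undergoes a stereospecific 1,2-metalate shift of the primary alkyl group with inversion at the carbenoid carbon (lithiation–borylation, Matteson-type homologation), setting C11 as S under reagent control.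

Step 11
Reactants: 19 2-[(2S,6S)-7-(methoxymethoxy)-6-methylheptan-2-yl]-4,4,5,5-tetramethyl-1,3,2-dioxaborolane
Product: 20 [(2S,6S)-7-(methoxymethoxy)-6-methylheptan-2-yl]boronic acid
Conditions: NaIO4 (3 equiv), NH4OAc (3 equiv), acetone/H2O (1:1), rt
Reagents that add atoms: water, O
Why: Hydrolysis of the pinacol ester is driven to completion by periodate cleavage of the released pinacol and does not touch the C–B stereocentre.

Step 12
Reactants: 11 (4R)-6-methoxy-5-(methoxymethoxy)-4-methyl-3,4-dihydronaphthalen-1(2H)-one; 20 [(2S,6S)-7-(methoxymethoxy)-6-methylheptan-2-yl]boronic acid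
Product: 24 (1S,4R)-6-methoxy-5-(methoxymethoxy)-1-[(2S,6S)-7-(methoxymethoxy)-6-methylheptan-2-yl]-4-methyl-1,2,3,4-tetrahydronaphthalene, via tosylhydrazone 21 (not isolated), via diazoalkane 22 (not isolated), via tertiary boronic acid 23 (not isolated)
Conditions: TsNHNH2 (1.1 equiv), 1,4-dioxane, 80 °C; then 20 (1.5 equiv), K2CO3 (3 equiv), CsF (2 equiv), H2O (3 equiv), 110 °C
Reagents that add atoms: none
Why: Proposed new method: one-pot tosylhydrazone formation and Bamford–Stevens diazo generation, then carboborylation of the diazo carbon by the α-chiral secondary alkylboronic acid, in which boron bonds on the face anti to the pseudo-axial C1 methyl (held axial by A1,3 strain with the peri OMOM group), the sec-alkyl group shifts 1,2 from boron to C4 with loss of N2 (retention in the migrating carbon, so 11S is carried over from 20) and the tertiary benzylic boronic acid 23 is protodeboronated with retention by fluoride/water, leaving the side chain trans to the methyl group (4S); the closest known reactions are the metal-free reductive coupling of N-tosylhydrazones with boronic acids (Barluenga–Valdés coupling, known for aryl and simple alkyl boronic acids and cyclic ketone hydrazones) and the stereoretentive protodeboronation of tertiary benzylic boronates, and what is new is the transfer of an enantioenriched α-branched secondary alkyl group with 1,4-diastereocontrol.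

Step 13
Reactants: 24 (1S,4R)-6-methoxy-5-(methoxymethoxy)-1-[(2S,6S)-7-(methoxymethoxy)-6-methylheptan-2-yl]-4-methyl-1,2,3,4-tetrahydronaphthalene
Product: 26 methyl (5R,8S)-3-methoxy-4-(methoxymethoxy)-8-[(2S,6S)-7-(methoxymethoxy)-6-methylheptan-2-yl]-5-methyl-5,6,7,8-tetrahydronaphthalene-2-carboxylate, via aryllithium 25 (not isolated)
Conditions: s-BuLi (1.5 equiv), TMEDA, THF, −78 → −40 °C; then cannulated into ClCO2Me (3 equiv), THF, −78 °C
Reagents that add atoms: methyl chloroformate, COC(=O)Cl
Why: Directed ortho-metalation occurs at C6, the only aromatic C–H next to a directing group (ortho to OMe; the OMOM group has no free ortho position), and acylation of the aryllithium with the chloroformate gives the methyl ester.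

Step 14
Reactants: 26 methyl (5R,8S)-3-methoxy-4-(methoxymethoxy)-8-[(2S,6S)-7-(methoxymethoxy)-6-methylheptan-2-yl]-5-methyl-5,6,7,8-tetrahydronaphthalene-2-carboxylate
Product: 27 methyl (5R,8S)-4-hydroxy-8-[(2S,6S)-7-hydroxy-6-methylheptan-2-yl]-3-methoxy-5-methyl-5,6,7,8-tetrahydronaphthalene-2-carboxylate (target)
Conditions: HCl (3 M in MeOH), 45 °C
Reagents that add atoms: none
Why: Acid-catalysed transacetalisation to methanol removes the aryl and the alkyl MOM ether in one operation, the methyl ester is inert in methanol, and no stereocentre is affected.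

**Compound list**
1 | catechol (benzene-1,2-diol) | Oc1ccccc1O | starting material
2 | guaiacol (2-methoxyphenol) | COc1ccccc1O | intermediate
3 | 1-methoxy-2-(methoxymethoxy)benzene | COCOc1ccccc1OC | intermediate
4 | cyclopropyl methyl ketone (1-cyclopropylethan-1-one) | CC(=O)C1CC1 | starting material
5 | [3-methoxy-2-(methoxymethoxy)phenyl]lithium | [Li]c1cccc(OC)c1OCOC | intermediate
6 | 1-cyclopropyl-1-[3-methoxy-2-(methoxymethoxy)phenyl]ethan-1-ol (racemic) | COCOc1c(OC)cccc1C(C)(O)C1CC1 | intermediate
7 | 1-cyclopropyl-1-[3-methoxy-2-(methoxymethoxy)phenyl]ethylium (cyclopropylcarbinyl cation) | C[C+](C1CC1)c1cccc(OC)c1OCOC | intermediate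
8 | 6-methoxy-5-(methoxymethoxy)-4-methyl-1,2-dihydronaphthalene | CC1=CCCc2ccc(OC)c(OCOC)c12 | intermediate
9 | (1R)-7-methoxy-8-(methoxymethoxy)-1-methyl-1,2,3,4-tetrahydronaphthalene | COc1ccc2c(c1OCOC)[C@H](C)CCC2 | intermediate
10 | (4R)-6-methoxy-5-(methoxymethoxy)-4-methyl-1,2,3,4-tetrahydronaphthalen-1-ol (both C1 epimers) | COc1ccc2c(c1OCOC)[C@H](C)CCC2O | intermediate
11 | (4R)-6-methoxy-5-(methoxymethoxy)-4-methyl-3,4-dihydronaphthalen-1(2H)-one | COc1ccc2c(c1OCOC)[C@H](C)CCC2=O | intermediate
12 | ethanol | CCO | starting material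
13 | ethyl N,N-diisopropylcarbamate | CCOC(=O)N(C(C)C)C(C)C | intermediate
14 | (2S)-2-methylpent-4-en-1-ol | C=CC[C@H](C)CO | starting material
15 | (4S)-5-(methoxymethoxy)-4-methylpent-1-ene | C=CC[C@H](C)COCOC | intermediate
16 | 2-[(4S)-5-(methoxymethoxy)-4-methylpentyl]-4,4,5,5-tetramethyl-1,3,2-dioxaborolane | CC1(C)OB(CCC[C@H](C)COCOC)OC1(C)C | intermediate
17 | (1R)-1-lithioethyl N,N-diisopropylcarbamate | [Li][C@H](C)OC(=O)N(C(C)C)C(C)C | intermediate
18 | lithium [(1R)-1-(N,N-diisopropylcarbamoyloxy)ethyl][(4S)-5-(methoxymethoxy)-4-methylpentyl](pinacolato)borate | [Li+].CC1(C)O[B-](CCC[C@H](C)COCOC)([C@H](C)OC(=O)N(C(C)C)C(C)C)OC1(C)C | intermediate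
19 | 2-[(2S,6S)-7-(methoxymethoxy)-6-methylheptan-2-yl]-4,4,5,5-tetramethyl-1,3,2-dioxaborolane | CC1(C)OB(OC1(C)C)[C@@H](C)CCC[C@H](C)COCOC | intermediate
20 | [(2S,6S)-7-(methoxymethoxy)-6-methylheptan-2-yl]boronic acid | OB(O)[C@@H](C)CCC[C@H](C)COCOC | intermediate
21 | N'-[(4R)-6-methoxy-5-(methoxymethoxy)-4-methyl-3,4-dihydronaphthalen-1(2H)-ylidene]-4-methylbenzenesulfonohydrazide | COc1ccc2c(c1OCOC)[C@H](C)CCC2=NNS(=O)(=O)c1ccc(C)cc1 | intermediate
22 | (4R)-1-diazo-6-methoxy-5-(methoxymethoxy)-4-methyl-1,2,3,4-tetrahydronaphthalene | COc1ccc2c(c1OCOC)[C@H](C)CCC2=[N+]=[N-] | intermediate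
23 | [(1S,4R)-6-methoxy-5-(methoxymethoxy)-1-[(2S,6S)-7-(methoxymethoxy)-6-methylheptan-2-yl]-4-methyl-1,2,3,4-tetrahydronaphthalen-1-yl]boronic acid | COc1ccc2c(c1OCOC)[C@H](C)CC[C@@]2(B(O)O)[C@@H](C)CCC[C@H](C)COCOC | intermediate
24 | (1S,4R)-6-methoxy-5-(methoxymethoxy)-1-[(2S,6S)-7-(methoxymethoxy)-6-methylheptan-2-yl]-4-methyl-1,2,3,4-tetrahydronaphthalene | COc1ccc2c(c1OCOC)[C@H](C)CC[C@H]2[C@@H](C)CCC[C@H](C)COCOC | intermediate
25 | [(5R,8S)-3-methoxy-4-(methoxymethoxy)-8-[(2S,6S)-7-(methoxymethoxy)-6-methylheptan-2-yl]-5-methyl-5,6,7,8-tetrahydronaphthalen-2-yl]lithium | [Li]c1cc2c(c(OCOC)c1OC)[C@H](C)CC[C@H]2[C@@H](C)CCC[C@H](C)COCOC | intermediate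
26 | methyl (5R,8S)-3-methoxy-4-(methoxymethoxy)-8-[(2S,6S)-7-(methoxymethoxy)-6-methylheptan-2-yl]-5-methyl-5,6,7,8-tetrahydronaphthalene-2-carboxylate | COC(=O)c1cc2c(c(OCOC)c1OC)[C@H](C)CC[C@H]2[C@@H](C)CCC[C@H](C)COCOC | intermediate
27 | methyl (5R,8S)-4-hydroxy-8-[(2S,6S)-7-hydroxy-6-methylheptan-2-yl]-3-methoxy-5-methyl-5,6,7,8-tetrahydronaphthalene-2-carboxylate | COC(=O)c1cc2c(c(O)c1OC)[C@H](C)CC[C@H]2[C@@H](C)CCC[C@H](C)CO | target

**Step count and risks**
Total: 14 steps. Longest linear sequence: 9 steps (1–6, 12–14); the side chain (steps 7–11) joins at step 12.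

Step 12 (the new coupling) is the most likely to fail. The diazo compound may give the Bamford–Stevens alkene, the facial selectivity at C4 may be low, or the protodeboronation may not be retentive. The fallback uses known chemistry, sets out from 11 and comes back at 24. (R)-Me-CBS (10 mol %), BH3·SMe2, THF, −20 °C reduces 11 under catalyst control to the cis alcohol (1S,4R)-6-methoxy-5-(methoxymethoxy)-4-methyl-1,2,3,4-tetrahydronaphthalen-1-ol F1. NaH and iPr2NCOCl in THF at reflux give its N,N-diisopropylcarbamate F2. Deprotonation with s-BuLi in Et2O at −78 °C (retention), addition of pinacol boronate 19 and MgBr2/MeOH at reflux give the tertiary boronic ester F3, by borylation with retention and a 1,2-metalate shift with inversion at C4 and retention in the migrating C11. TBAF·3H2O in toluene at 50 °C (protodeboronation with retention) returns 24. Step 11 is then not needed.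

Step 4 (cationic ring expansion) is second. The ortho OMOM oxygen can trap the cation or the MOM group can be lost, and water can open the cation to a homoallylic alcohol. The fallback sets out from 3 and comes back at 11, so it also bypasses steps 5 and 6. n-BuLi, then N-methoxy-N-methylacetamide, gives 1-[3-methoxy-2-(methoxymethoxy)phenyl]ethan-1-one F4. Wittig olefination with (2-carboxyethyl)triphenylphosphonium bromide/NaHMDS gives (3E)-4-[3-methoxy-2-(methoxymethoxy)phenyl]pent-3-enoic acid F5. Carboxy-directed Ir–spiro-phosphinooxazoline asymmetric hydrogenation (H2, Et3N, MeOH) gives (4R)-4-[3-methoxy-2-(methoxymethoxy)phenyl]pentanoic acid F6. Eaton's reagent closes the ring by Friedel–Crafts acylation para to OMe, with loss of the MOM group, to give (4R)-5-hydroxy-6-methoxy-4-methyl-3,4-dihydronaphthalen-1(2H)-one F7. NaH/MOMCl returns 11.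

Step 13 (late ortho-lithiation/carboxylation) is third. Lithiation could compete at a benzylic C–H or an OCH2O group, or the aryllithium could add twice to the ester. The fallback sets out from 24 and comes back at 26. Sterically controlled C–H borylation with [Ir(cod)OMe]2/dtbpy and B2pin2 in THF at 80 °C, at C6 (C5 is shielded by the C4 substituent), gives the aryl boronate 2-[(5R,8S)-3-methoxy-4-(methoxymethoxy)-8-[(2S,6S)-7-(methoxymethoxy)-6-methylheptan-2-yl]-5-methyl-5,6,7,8-tetrahydronaphthalen-2-yl]-4,4,5,5-tetramethyl-1,3,2-dioxaborolane F8. Pd(OAc)2/PPh3, CO (1 atm), MeOH and p-benzoquinone (oxidative methoxycarbonylation) return 26.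

**Further compounds**
F1 | step 12 | (1S,4R)-6-methoxy-5-(methoxymethoxy)-4-methyl-1,2,3,4-tetrahydronaphthalen-1-ol | COc1ccc2c(c1OCOC)[C@H](C)CC[C@@H]2O
F2 | step 12 | (1S,4R)-6-methoxy-5-(methoxymethoxy)-4-methyl-1,2,3,4-tetrahydronaphthalen-1-yl N,N-diisopropylcarbamate | COc1ccc2c(c1OCOC)[C@H](C)CC[C@@H]2OC(=O)N(C(C)C)C(C)C
F3 | step 12 | 2-[(1S,4R)-6-methoxy-5-(methoxymethoxy)-1-[(2S,6S)-7-(methoxymethoxy)-6-methylheptan-2-yl]-4-methyl-1,2,3,4-tetrahydronaphthalen-1-yl]-4,4,5,5-tetramethyl-1,3,2-dioxaborolane | COc1ccc2c(c1OCOC)[C@H](C)CC[C@@]2(B1OC(C)(C)C(C)(C)O1)[C@@H](C)CCC[C@H](C)COCOC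
F4 | step 4 | 1-[3-methoxy-2-(methoxymethoxy)phenyl]ethan-1-one | COCOc1c(OC)cccc1C(C)=O
F5 | step 4 | (3E)-4-[3-methoxy-2-(methoxymethoxy)phenyl]pent-3-enoic acid | COCOc1c(OC)cccc1/C(C)=C/CC(O)=O
F6 | step 4 | (4R)-4-[3-methoxy-2-(methoxymethoxy)phenyl]pentanoic acid | COCOc1c(OC)cccc1[C@H](C)CCC(O)=O
F7 | step 4 | (4R)-5-hydroxy-6-methoxy-4-methyl-3,4-dihydronaphthalen-1(2H)-one | COc1ccc2c(c1O)[C@H](C)CCC2=O
F8 | step 13 | 2-[(5R,8S)-3-methoxy-4-(methoxymethoxy)-8-[(2S,6S)-7-(methoxymethoxy)-6-methylheptan-2-yl]-5-methyl-5,6,7,8-tetrahydronaphthalen-2-yl]-4,4,5,5-tetramethyl-1,3,2-dioxaborolane | CC1(C)OB(OC1(C)C)c1cc2c(c(OCOC)c1OC)[C@H](C)CC[C@H]2[C@@H](C)CCC[C@H](C)COCOC
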